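**Retrosynthetic overview**
1. The C3=C4/C5-OH allylic alcohol is carried as the 4,5-epoxide of commercial (−)-caryophyllene oxide. That material supplies the cyclobutane, the nine-membered ring and C1, C5 and C9. The epoxide is opened last by syn β-elimination.
2. The dihydropyran C8–O–C3' bond comes from the tertiary C8 alcohol adding to, and eliminating from, the activated triketone enol.
3. Key bond C7'–C13: the enone β-carbon of an isopentylidene triketone is turned into a nickel homoenolate (1-siloxyallylnickel). It is joined to the CH2–I carbon of an iodohydrin, so two electrophilic carbons are coupled.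
4. The C8–O stereocentre comes from peripheral epoxidation of the exocyclic methylene, followed by iodide opening at CH2. The triketone comes from dearomative tetramethylation of phloroacetophenone, deacetylation and Knoevenagel condensation.
5. Ring order: cyclobutane and nine-membered ring (bought), then the triketone ring (steps 1–2), then the dihydropyran (step 7).

Assumption and labels: commercial (−)-caryophyllene oxide is the (1R,4R,5R,9S) isomer. Caryophyllane numbers are used: C1/C9 ring fusion, CH3-12 on C4, C13 on C8, gem-dimethyl on C11. Primed numbers cover the triketone half: C2' is bonded to C7', C3' is bonded to the pyran O, and C7' is the CH bearing isobutyl.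

Step 1
Reactants: 1 2',4',6'-trihydroxyacetophenone
Product: 2 2-acetyl-3-hydroxy-4,4,6,6-tetramethylcyclohex-2-ene-1,5-dione (acetylsyncarpic acid)
Conditions: MeI (6 equiv), NaOMe (5 equiv), MeOH, reflux; then aq HCl
Reagents that add atoms: iodomethane, CI
Why: Exhaustive dearomative C-methylation of an acylphloroglucinol, in which the phenolate is alkylated at its two free ring carbons until both are quaternary while the acetyl group blocks the third carbon, and no stereocentre is formed.

Step 2
Reactants: 2 acetylsyncarpic acid
Product: 3 syncarpic acid (5-hydroxy-2,2,6,6-tetramethylcyclohex-4-ene-1,3-dione)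
Conditions: 6 M aq HCl, reflux
Reagents that add atoms: none
Why: Acid-catalysed retro-Claisen deacylation of the tricarbonylmethane expels acetic acid and frees C2' as the only nucleophilic carbon, and no stereocentre is formed.

Step 3
Reactants: 3 syncarpic acid; 4 isovaleraldehyde (3-methylbutanal, 1.5 equiv)
Product: 5 2,2,4,4-tetramethyl-6-(3-methylbutylidene)cyclohexane-1,3,5-trione
Conditions: L-proline (10 mol %), CH2Cl2, 23 °C; used promptly
Reagents that add atoms: none
Why: Amine-catalysed Knoevenagel condensation, in which the flanking gem-dimethyl groups slow a second Michael addition so the alkylidene can be isolated, and the symmetric dione allows no alkene isomers.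

Step 4
Reactants: 6 (−)-caryophyllene oxide, (1R,4R,5R,9S)-4,5-epoxycaryophyll-8(13)-ene
Product: 7 (1R,4R,5R,8R,9S)-4,5:8,13-diepoxycaryophyllane
Conditions: mCPBA (1.2 equiv), CH2Cl2, 0 °C
Reagents that add atoms: 3-chloroperoxybenzoic acid, OOC(=O)c1cccc(Cl)c1
Why: Prilezhaev epoxidation of the only alkene, in which the C8=CH2 bond eclipses C9–H in the reactive conformer (least allylic strain), the ring interior shields the inner face and cyclobutane CH2-10 hinders the other rotamer, so oxygen arrives from the periphery and gives the 8R spiro-epoxide with C13 on the side of H-9 (about 4:1 expected, minor 8S isomer removed by chromatography).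

Step 5
Reactants: 7 diepoxide
Product: 8 (1R,4R,5R,8R,9S)-4,5-epoxy-13-iodocaryophyllan-8-ol
Conditions: LiI (1.5 equiv), AcOH (1.5 equiv), THF, 0 to 23 °C, dark
Reagents that add atoms: lithium iodide, [Li+].[I-]
Why: Regioselective SN2 opening of an epoxide to a halohydrin, in which iodide attacks the exposed CH2 of the spiro-epoxide so the C8–O bond and its configuration are kept, while the 4,5-epoxide survives because both of its backside trajectories point into the ring interior.

Step 6
Reactants: 5 isopentylidene triketone (1.5 equiv); 8 iodohydrin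
Product: 11 (1R,4R,5R,8S,9S,7'R)-13-[3-methyl-1-(2-hydroxy-3,3,5,5-tetramethyl-4,6-dioxocyclohex-1-enyl)butyl]-4,5-epoxycaryophyllan-8-ol, via siloxyallylnickel chloride 9 (not isolated), via trimethylsilyl enol ether 10 (not isolated)
Conditions: 5, Ni(cod)2 (1.5 equiv), Me3SiCl (1.5 equiv), toluene, 23 °C, 1 h; then 8, DMF, visible light (tungsten lamp), 15 °C; aq NH4Cl
Reagents that add atoms: none
Why: Proposed new method: zerovalent nickel adds oxidatively to the enone of 5 once Me3SiCl caps the oxygen, so the normally electrophilic β-carbon C7' becomes the carbon terminus of an η3-1-siloxyallyl ligand on divalent nickel (a homoenolate equivalent), which under light enters a radical chain with the equally electrophilic CH2–I carbon of 8 (iodine abstraction, capture of the β-hydroxyalkyl radical at nickel, reductive elimination from trivalent nickel at the allyl terminus remote from OSiMe3), the closest known reaction type being the reversed-polarity conjugate addition of enone-derived siloxyallylnickel halides to alkyl halides (Corey–Semmelhack-type allylnickel coupling) together with nickel couplings of epoxide-derived iodohydrins that keep the β-hydroxyl; C8 is untouched (its descriptor becomes S only through CIP priorities) and C7' is set by 1,3-induction, since in the staggered bond-forming geometry with C9 anti to C7' and C8 anti to C2' the isobutyl group lies beside the small free OH rather than beside C7H2, which gives 7'R (about 3:1 expected, epimer removed after step 7).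

Step 7
Reactants: 11 hydroxy triketone
Product: 13 (1R,4R,5R,8S,9S,7'R)-4,5-epoxycaryophyllane spiro-fused at C8 to 4-isobutyl-6,6,8,8-tetramethyl-3,4-dihydro-2H-chromene-5,7(6H,8H)-dione (C8 = chromene C2; C13 = C3; C7' = C4), via enol mesylate 12 (not isolated)
Conditions: MsCl (1.2 equiv), K2CO3 (4 equiv), MeCN, 0 °C, then 50 °C
Reagents that add atoms: none
Why: Activation of the vinylogous acid as its enol sulfonate followed by intramolecular oxa-Michael addition–elimination of the tertiary alcohol at C3' closes the six-membered ring under basic conditions that spare the epoxide, and because neither the C8–O nor the C7'–H bond is broken both stereocentres are retained.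

Step 8
Reactants: 13 epoxy spiro-chromenedione
Product: 15 tomentodione O, (1R,3Z,5R,8S,9S,7'R)-caryophyll-3-en-5-ol spiro-fused at C8 to the same chromenedione, via diethylaluminium alkoxide 14 (not isolated)
Conditions: Et2Al(TMP) (4 equiv; from 2,2,6,6-tetramethylpiperidine, n-BuLi, Et2AlCl), toluene, 0 to 23 °C; aq potassium sodium tartrate
Reagents that add atoms: none
Why: Aluminium amide epoxide-to-allylic-alcohol isomerisation (concerted syn β-elimination), in which aluminium binds the epoxide oxygen, the tertiary C4–O bond breaks and the hindered amide takes the syn hydrogen from C3 (the branch cis to H-5) rather than from CH3-12; C5–O is never broken so 5R is retained, the cis (3Z) alkene is expected because it releases the strain of the trans-bridged nine-membered ring, and the triketone half has no enolisable hydrogen.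

**Compound list**
1 | 2',4',6'-trihydroxyacetophenone | CC(=O)c1c(O)cc(O)cc1O | starting material
2 | 2-acetyl-3-hydroxy-4,4,6,6-tetramethylcyclohex-2-ene-1,5-dione (acetylsyncarpic acid) | CC(=O)C1=C(O)C(C)(C)C(=O)C(C)(C)C1=O | intermediate
3 | syncarpic acid (enol form) | CC1(C)C(O)=CC(=O)C(C)(C)C1=O | intermediate
4 | isovaleraldehyde | CC(C)CC=O | starting material
5 | 2,2,4,4-tetramethyl-6-(3-methylbutylidene)cyclohexane-1,3,5-trione | CC(C)CC=C1C(=O)C(C)(C)C(=O)C(C)(C)C1=O | intermediate
6 | (−)-caryophyllene oxide (1R,4R,5R,9S) | C[C@@]12CC[C@@H]3[C@H](CC3(C)C)C(=C)CC[C@H]1O2 | starting material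
7 | (1R,4R,5R,8R,9S)-4,5:8,13-diepoxycaryophyllane | C[C@@]12CC[C@@H]3[C@H](CC3(C)C)[C@@]4(CO4)CC[C@H]1O2 | intermediate
8 | (1R,4R,5R,8R,9S)-4,5-epoxy-13-iodocaryophyllan-8-ol | C[C@@]12CC[C@@H]3[C@H](CC3(C)C)[C@@](O)(CI)CC[C@H]1O2 | intermediate
9 | chloro[η3-1-(trimethylsiloxy)allyl]nickel complex of 5 (chloride-bridged dimer; SMILES drawn as the C7'-σ-bonded monomer) | CC(C)CC([Ni]Cl)C1=C(O[Si](C)(C)C)C(C)(C)C(=O)C(C)(C)C1=O | intermediate
10 | trimethylsilyl enol ether of 11 | C[C@@]12CC[C@@H]3[C@H](CC3(C)C)[C@@](O)(C[C@@H](CC(C)C)C4=C(O[Si](C)(C)C)C(C)(C)C(=O)C(C)(C)C4=O)CC[C@H]1O2 | intermediate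
11 | (1R,4R,5R,8S,9S,7'R)-hydroxy triketone (enol form) | C[C@@]12CC[C@@H]3[C@H](CC3(C)C)[C@@](O)(C[C@@H](CC(C)C)C4=C(O)C(C)(C)C(=O)C(C)(C)C4=O)CC[C@H]1O2 | intermediate
12 | enol methanesulfonate of 11 | C[C@@]12CC[C@@H]3[C@H](CC3(C)C)[C@@](O)(C[C@@H](CC(C)C)C4=C(OS(C)(=O)=O)C(C)(C)C(=O)C(C)(C)C4=O)CC[C@H]1O2 | intermediate
13 | (1R,4R,5R,8S,9S,7'R)-epoxy spiro-chromenedione | C[C@@]12CC[C@@H]3[C@H](CC3(C)C)[C@]3(CC[C@H]1O2)C[C@@H](CC(C)C)C1=C(O3)C(C)(C)C(=O)C(C)(C)C1=O | intermediate
14 | O-diethylaluminium alkoxide of 15 | C/C1=C/C[C@@H]2[C@H](CC2(C)C)[C@]2(CC[C@H]1O[Al](CC)CC)C[C@@H](CC(C)C)C1=C(O2)C(C)(C)C(=O)C(C)(C)C1=O | intermediate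
15 | tomentodione O | C/C1=C/C[C@@H]2[C@H](CC2(C)C)[C@]2(CC[C@H]1O)C[C@@H](CC(C)C)C1=C(O2)C(C)(C)C(=O)C(C)(C)C1=O | target

**Step count**
- Total step count: 8.
- Longest linear sequence: 6 (steps 1, 2, 3, 6, 7, 8).

**Steps most likely to fail**

Step 6. The allylnickel may not form cleanly from the doubly activated enone. The β-hydroxyalkyl group may be lost from nickel as alkene. The C7' ratio may be low.

The fallback sets out from 7 (with 5) and returns at 11. It moves the polarity reversal from the enone carbon to the oxirane carbon.
- The spiro-epoxide of 7 is opened at CH2 with PhSO2Na (DMF–H2O, 80 °C) to give the β-hydroxy sulfone F1.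
- Double deprotonation (n-BuLi, 2.1 equiv, THF, −78 °C) puts the carbanion on C13, and it adds 1,4 to 5 to give the sulfonyl Michael adduct F2.
- This addition is reversible, so the less congested 1,3-relationship can build up.
- Reductive desulfonylation with Na(Hg) and Na2HPO4 in MeOH then gives 11. The free alkoxide is a poor leaving group, so elimination should stay minor.

Step 8. The amide may deliver the trans alkene by least motion, or some exocyclic alkene.

The fallback sets out from 13 and returns at 15. It accepts the trans geometry and corrects it afterwards.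
- The aluminium amide elimination is run to the (3E,5R)-allylic alcohol F3.
- F3 is then equilibrated with catalytic PhSSPh under near-UV light in benzene.
- Reversible thiyl-radical addition at C3 frees rotation about C3–C4, and release of the trans-cyclononene strain drives the mixture to the 3Z isomer.
- C5 is not touched.

Step 4. Peracid may give the wrong face or a poor ratio at C8.

The fallback sets out from 6 and returns at 7. It forms the C8–C13 bond, rather than the C8–O bond, on the open face.
- Ozonolysis of 6 (O3, CH2Cl2, −78 °C; Me2S) gives the nor-ketone kobusone F4.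
- Dimethylsulfonium methylide (Me3SI, KOtBu, DMSO–THF, 0 °C; Corey–Chaykovsky epoxidation) delivers CH2 from the periphery.
- This gives the opposite sense at C8 to peracid attack on the same conformer.

**Further compounds**
F1 | step 6 | (1R,4R,5R,8R,9S)-4,5-epoxy-13-(phenylsulfonyl)caryophyllan-8-ol | C[C@@]12CC[C@@H]3[C@H](CC3(C)C)[C@@](O)(CS(=O)(=O)c4ccccc4)CC[C@H]1O2
F2 | step 6 | 13-phenylsulfonyl derivative of 11 (mixture at C13) | C[C@@]12CC[C@@H]3[C@H](CC3(C)C)[C@@](O)(C([C@@H](CC(C)C)C4=C(O)C(C)(C)C(=O)C(C)(C)C4=O)S(=O)(=O)c5ccccc5)CC[C@H]1O2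
F3 | step 8 | (3E)-isomer of 15 | C/C1=C\C[C@@H]2[C@H](CC2(C)C)[C@]2(CC[C@H]1O)C[C@@H](CC(C)C)C1=C(O2)C(C)(C)C(=O)C(C)(C)C1=O
F4 | step 4 | kobusone, (1R,4R,5R,9S)-4,5-epoxy-13-norcaryophyllan-8-one | C[C@@]12CC[C@@H]3[C@H](CC3(C)C)C(=O)CC[C@H]1O2
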